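The 2,3-dihydrobenzofuran is cut at C3a–C7a and C4–C5, which turns the arene into a 3-alkoxy-6-acetylpyridazine and a terminal alkyne joined through O1, C2 and C3. The feature used is that O1 on C7a stands para to the carbon substituent on C5 and ortho to C3a, exactly the 3,6-pattern of the diazine. One thermal inverse-electron-demand [4+2] cycloaddition with loss of N2 then closes the benzene ring and the dihydrofuran ring together. The precursor is a syn-configured hex-5-en-1-yne-3,4-diol derivative from D-tartaric acid: it carries both ring stereocentres, the pyridazinyl ether on the allylic oxygen and the isovalerate on the propargylic oxygen.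

Key step: step 11

Assumption: dimethyl 2,3-O-isopropylidene-D-tartrate 1 is taken as a catalogue compound; otherwise it follows in one step from dimethyl D-tartrate (2,2-dimethoxypropane, TsOH).

Remarks on the design:
- The acetyl equivalent is placed on the diazine before the ether is made, so no zerovalent palladium meets the allylic heteroaryl ether or the alkyne.
- The propargylic oxygen carries a 4-methoxybenzyl ether during the alkoxide step, because an ester or a silyl group there could migrate to the neighbouring alkoxide.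
- The primary allylic oxygen carries a tert-butyldiphenylsilyl group, which survives the acetal hydrolysis.

Step 1
Reactants: 1 dimethyl (4S,5S)-2,2-dimethyl-1,3-dioxolane-4,5-dicarboxylate; 2 dimethyl (1-diazo-2-oxopropyl)phosphonate
Product: 4 methyl (4S,5R)-5-ethynyl-2,2-dimethyl-1,3-dioxolane-4-carboxylate, via aldehyde ester 3 (not isolated)
Conditions: iBu2AlH (1.0 equiv), CH2Cl2, −78 °C; then MeOH, K2CO3, 2, −78 °C to rt
Reagents that add atoms: dimethyl (1-diazo-2-oxopropyl)phosphonate 2, COP(=O)(OC)C(=[N+]=[N-])C(C)=O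
Why: Half-reduction of one of the two equivalent esters stops at the aluminium hemiacetal at −78 °C, and the aldehyde released by methanol is homologated in the same flask (Seyferth–Gilbert homologation with the Ohira–Bestmann reagent); both stereocentres come from D-tartaric acid and the trans-dioxolane is the more stable isomer, so the carbonate base should not erode them, and unreacted 1 can be recovered from this statistical monofunctionalisation.

Step 2
Reactants: 4 methyl (4S,5R)-5-ethynyl-2,2-dimethyl-1,3-dioxolane-4-carboxylate; 5 (trimethylsilyl)methylmagnesium chloride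
Product: 7 trimethyl{2-[(4R,5R)-5-ethynyl-2,2-dimethyl-1,3-dioxolan-4-yl]prop-2-en-1-yl}silane, via bis(silylmethyl) carbinol 6 (not isolated)
Conditions: 5 (5 equiv), CeCl3, THF, −78 °C to rt; then SiO2, CH2Cl2, rt
Reagents that add atoms: (trimethylsilyl)methylmagnesium chloride 5, C[Si](C)(C)C[Mg]Cl
Why: The non-basic organocerium reagent adds twice to the ester, and acid-induced Peterson elimination of one β-hydroxysilane arm of carbinol 6 gives the 2-substituted allylsilane (known ester-to-allylsilane conversion); one equivalent of reagent is spent on the alkyne hydrogen and the α-stereocentre is not enolised.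

Step 3
Reactants: 7 trimethyl{2-[(4R,5R)-5-ethynyl-2,2-dimethyl-1,3-dioxolan-4-yl]prop-2-en-1-yl}silane
Product: 9 2-[(4R,5R)-5-ethynyl-2,2-dimethyl-1,3-dioxolan-4-yl]prop-2-en-1-ol, via epoxysilane 8 (not isolated)
Conditions: mCPBA (1.05 equiv), CH2Cl2, 0 °C; then AcOH (cat.), MeOH, rt
Reagents that add atoms: 3-chloroperoxybenzoic acid, OOC(=O)c1cccc(Cl)c1
Why: Prilezhaev epoxidation of the electron-rich allylsilane double bond is followed by acid-induced, β-silicon-assisted opening of epoxysilane 8 with loss of the silyl group, giving the transposed allylic alcohol, which for a 2-substituted allyl unit has the same constitution; the alkyne does not react with the peracid.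

Step 4
Reactants: 9 2-[(4R,5R)-5-ethynyl-2,2-dimethyl-1,3-dioxolan-4-yl]prop-2-en-1-ol
Product: 10 tert-butyl({2-[(4R,5R)-5-ethynyl-2,2-dimethyl-1,3-dioxolan-4-yl]prop-2-en-1-yl}oxy)diphenylsilane
Conditions: TBDPSCl, imidazole, CH2Cl2, 0 °C to rt
Reagents that add atoms: tert-butyl(chloro)diphenylsilane, CC(C)(C)[Si](Cl)(c1ccccc1)c1ccccc1
Why: Silylation of the only hydroxyl with imidazole as nucleophilic catalyst and base; the bulky silyl ether is chosen because it has to survive the aqueous acid of step 5.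

Step 5
Reactants: 10 tert-butyl({2-[(4R,5R)-5-ethynyl-2,2-dimethyl-1,3-dioxolan-4-yl]prop-2-en-1-yl}oxy)diphenylsilane
Product: 11 (3R,4R)-2-({[tert-butyl(diphenyl)silyl]oxy}methyl)hex-1-en-5-yne-3,4-diol
Conditions: AcOH/H2O (4:1), 55 °C
Reagents that add atoms: none
Why: Acid-catalysed hydrolysis of the isopropylidene acetal; the tert-butyldiphenylsilyl ether and the alkyne are stable to aqueous acetic acid, and no C–O bond at a stereocentre is broken.

Step 6
Reactants: 11 (3R,4R)-2-({[tert-butyl(diphenyl)silyl]oxy}methyl)hex-1-en-5-yne-3,4-diol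
Product: 12 (3R,4R)-2-({[tert-butyl(diphenyl)silyl]oxy}methyl)-4-[(4-methoxyphenyl)methoxy]hex-1-en-5-yn-3-ol
Conditions: NaH (1.0 equiv), 4-MeOC6H4CH2Cl, Bu4NI (cat.), THF/DMF, −20 to 0 °C
Reagents that add atoms: 4-methoxybenzyl chloride, COc1ccc(CCl)cc1
Why: Williamson etherification of the mono-alkoxide: the propargylic hydroxyl is the more acidic (adjacent sp carbon) and the less hindered of the two, so it should be alkylated in preference to the allylic hydroxyl flanked by the branched silyloxymethyl-vinyl group; any regioisomer or bis-ether is removed by chromatography.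

Step 7
Reactants: 13 3,6-dichloropyridazine; 14 tributyl(1-ethoxyethenyl)stannane
Product: 15 3-chloro-6-(1-ethoxyethenyl)pyridazine
Conditions: Pd(PPh3)2Cl2 (3 mol %), 13 (2 equiv), DMF, 90 °C
Reagents that add atoms: tributyl(1-ethoxyethenyl)stannane 14, CCCC[Sn](CCCC)(CCCC)C(=C)OCC
Why: Stille coupling at one of the two equivalent C–Cl bonds, with the dichloride in excess to hold the reaction at mono-coupling.

Step 8
Reactants: 12 (3R,4R)-2-({[tert-butyl(diphenyl)silyl]oxy}methyl)-4-[(4-methoxyphenyl)methoxy]hex-1-en-5-yn-3-ol; 15 3-chloro-6-(1-ethoxyethenyl)pyridazine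
Product: 17 1-(6-{[(3R,4R)-2-({[tert-butyl(diphenyl)silyl]oxy}methyl)-4-[(4-methoxyphenyl)methoxy]hex-1-en-5-yn-3-yl]oxy}pyridazin-3-yl)ethan-1-one, via enol ether 16 (not isolated)
Conditions: NaH (1.2 equiv), THF/DMF, 0 °C; 15, 0 to 45 °C; then 1 M HCl, THF, 0 °C
Reagents that add atoms: 3-chloro-6-(1-ethoxyethenyl)pyridazine 15, CCOC(=C)c1ccc(Cl)nn1; water, O
Why: Nucleophilic aromatic substitution (addition–elimination at C3 of the diazine) by the allylic alkoxide leaves the carbinol C–O bond and its configuration untouched, and the enol ether 16 is hydrolysed to the methyl ketone on the acidic work-up.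

Step 9
Reactants: 17 1-(6-{[(3R,4R)-2-({[tert-butyl(diphenyl)silyl]oxy}methyl)-4-[(4-methoxyphenyl)methoxy]hex-1-en-5-yn-3-yl]oxy}pyridazin-3-yl)ethan-1-one
Product: 18 1-(6-{[(3R,4R)-2-({[tert-butyl(diphenyl)silyl]oxy}methyl)-4-hydroxyhex-1-en-5-yn-3-yl]oxy}pyridazin-3-yl)ethan-1-one
Conditions: DDQ (1.3 equiv), CH2Cl2/pH 7 buffer, 0 °C to rt
Reagents that add atoms: none
Why: Oxidative cleavage of the 4-methoxybenzyl ether by DDQ (hydride abstraction at the electron-rich benzylic position, then hydrolysis of the oxocarbenium ion); the electron-poor diazine, the silyl ether and the unsaturations are inert, and no base is present that could move the heteroaryl group to the freed hydroxyl.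

Step 10
Reactants: 18 1-(6-{[(3R,4R)-2-({[tert-butyl(diphenyl)silyl]oxy}methyl)-4-hydroxyhex-1-en-5-yn-3-yl]oxy}pyridazin-3-yl)ethan-1-one; 19 3-methylbutanoyl chloride
Product: 20 (3R,4R)-4-[(6-acetylpyridazin-3-yl)oxy]-5-({[tert-butyl(diphenyl)silyl]oxy}methyl)hex-5-en-1-yn-3-yl 3-methylbutanoate
Conditions: 19, pyridine, DMAP (cat.), CH2Cl2, 0 °C
Reagents that add atoms: 3-methylbutanoyl chloride 19, CC(C)CC(=O)Cl
Why: DMAP-catalysed acylation of the propargylic alcohol under weakly basic conditions, so that neither acyl nor heteroaryl migration through an alkoxide can occur; configuration is retained because only the O–H bond reacts.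

Step 11
Reactants: 20 (3R,4R)-4-[(6-acetylpyridazin-3-yl)oxy]-5-({[tert-butyl(diphenyl)silyl]oxy}methyl)hex-5-en-1-yn-3-yl 3-methylbutanoate
Product: 22 (2R,3R)-5-acetyl-2-(3-{[tert-butyl(diphenyl)silyl]oxy}prop-1-en-2-yl)-2,3-dihydro-1-benzofuran-3-yl 3-methylbutanoate, via bridged diaza cycloadduct 21 (not isolated)
Conditions: 1,2-dichlorobenzene (0.02 M), BHT (cat.), 160 °C, sealed tube, Ar
Reagents that add atoms: none
Why: The diazine, its LUMO lowered by the acetyl group, engages the tethered terminal alkyne across pyridazine C3 and C6 in an intramolecular inverse-electron-demand Diels–Alder reaction, and the bridged adduct 21 at once loses N2 by retro-[4+2] to give the arene; the closest known reaction type is the thermal conversion of 3-(but-3-ynyloxy)pyridazines into 2,3-dihydrobenzofurans. The benzene ring closes through the two new bonds C3a–C7a and C4–C5 (cycloaddition, then cycloreversion), and the dihydrofuran ring closes in the same event as the five-membered tether ring O1–C2–C3–C3a–C7a. No stereocentre is formed: C2 and C3 are the tartrate-derived tether carbons and are not touched, so their syn relation becomes the cis relation of the ring, and the bridgehead centres of 21 vanish on aromatisation. No regiochemistry has to be controlled, because the para relation of O1 and the acetyl group is already present in the 3,6-disubstituted diazine. What is needed is chemoselectivity over the O-to-N [3,3] shift of the allylic heteroaryl ether and over loss of isovaleric acid; the three-atom tether with two substituents (Thorpe–Ingold effect) and the acetyl activation should let the cycloaddition run below the temperature of those processes, and in the cis product H2 lies anti to the ester, so a thermal syn-elimination has no hydrogen to use.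

Step 12
Reactants: 22 (2R,3R)-5-acetyl-2-(3-{[tert-butyl(diphenyl)silyl]oxy}prop-1-en-2-yl)-2,3-dihydro-1-benzofuran-3-yl 3-methylbutanoate
Product: 23 (2R,3R)-2-(3-{[tert-butyl(diphenyl)silyl]oxy}prop-1-en-2-yl)-5-[(1S)-1-hydroxyethyl]-2,3-dihydro-1-benzofuran-3-yl 3-methylbutanoate
Conditions: RuCl(p-cymene)[(S,S)-TsDPEN] (2 mol %), HCO2H/Et3N (5:2), CH2Cl2, 30 °C
Reagents that add atoms: none
Why: Noyori–Ikariya asymmetric transfer hydrogenation of the aryl methyl ketone: with the (S,S)-ligand the hydride is delivered to the Re face, which sets the (S)-carbinol under catalyst control, remote from and independent of C2 and C3; the esters, the silyl ether and the 1,1-disubstituted alkene are not reduced.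

Step 13
Reactants: 23 (2R,3R)-2-(3-{[tert-butyl(diphenyl)silyl]oxy}prop-1-en-2-yl)-5-[(1S)-1-hydroxyethyl]-2,3-dihydro-1-benzofuran-3-yl 3-methylbutanoate; 24 3-methylbut-2-enoic acid
Product: 25 (1S)-1-[(2R,3R)-2-(3-{[tert-butyl(diphenyl)silyl]oxy}prop-1-en-2-yl)-3-[(3-methylbutanoyl)oxy]-2,3-dihydro-1-benzofuran-5-yl]ethyl 3-methylbut-2-enoate
Conditions: 24, DCC, DMAP (cat.), CH2Cl2, 0 °C to rt
Reagents that add atoms: 3-methylbut-2-enoic acid 24, CC(C)=CC(=O)O
Why: Steglich esterification, which retains the carbinol configuration and avoids the vinylketene pathway by which the acid chloride and an amine base would deconjugate the senecioate.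

Step 14
Reactants: 25 (1S)-1-[(2R,3R)-2-(3-{[tert-butyl(diphenyl)silyl]oxy}prop-1-en-2-yl)-3-[(3-methylbutanoyl)oxy]-2,3-dihydro-1-benzofuran-5-yl]ethyl 3-methylbut-2-enoate
Product: 26 (1S)-1-[(2R,3R)-2-(3-hydroxyprop-1-en-2-yl)-3-[(3-methylbutanoyl)oxy]-2,3-dihydro-1-benzofuran-5-yl]ethyl 3-methylbut-2-enoate
Conditions: HF·pyridine, pyridine, THF, 0 °C to rt
Reagents that add atoms: none
Why: Fluoride-driven cleavage of the Si–O bond in a pyridine-buffered medium that should spare both esters, including the acid-sensitive 4-alkoxybenzylic senecioate.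

Step 15
Reactants: 26 (1S)-1-[(2R,3R)-2-(3-hydroxyprop-1-en-2-yl)-3-[(3-methylbutanoyl)oxy]-2,3-dihydro-1-benzofuran-5-yl]ethyl 3-methylbut-2-enoate
Product: 27 (1S)-1-[(2R,3R)-3-[(3-methylbutanoyl)oxy]-2-(3-oxoprop-1-en-2-yl)-2,3-dihydro-1-benzofuran-5-yl]ethyl 3-methylbut-2-enoate
Conditions: MnO2 (activated, excess), CH2Cl2, rt
Reagents that add atoms: none
Why: Selective oxidation of the primary allylic alcohol to the enal on MnO2 under neutral conditions, which avoid base-induced elimination of the C3 ester towards the benzofuran; no stereocentre is touched.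

Compound list
1 | dimethyl (4S,5S)-2,2-dimethyl-1,3-dioxolane-4,5-dicarboxylate (dimethyl 2,3-O-isopropylidene-D-tartrate) | CC1(C)O[C@H](C(=O)OC)[C@H](O1)C(=O)OC | starting material
2 | dimethyl (1-diazo-2-oxopropyl)phosphonate (Ohira–Bestmann reagent) | COP(=O)(OC)C(=[N+]=[N-])C(C)=O | starting material
3 | methyl (4S,5S)-5-formyl-2,2-dimethyl-1,3-dioxolane-4-carboxylate | CC1(C)O[C@H](C(=O)OC)[C@H](O1)C=O | intermediate
4 | methyl (4S,5R)-5-ethynyl-2,2-dimethyl-1,3-dioxolane-4-carboxylate | CC1(C)O[C@H](C(=O)OC)[C@H](O1)C#C | intermediate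
5 | (trimethylsilyl)methylmagnesium chloride | C[Si](C)(C)C[Mg]Cl | starting material
6 | 2-[(4S,5R)-5-ethynyl-2,2-dimethyl-1,3-dioxolan-4-yl]-1,3-bis(trimethylsilyl)propan-2-ol | CC1(C)O[C@H](C(O)(C[Si](C)(C)C)C[Si](C)(C)C)[C@H](O1)C#C | intermediate
7 | trimethyl{2-[(4R,5R)-5-ethynyl-2,2-dimethyl-1,3-dioxolan-4-yl]prop-2-en-1-yl}silane | CC1(C)O[C@H](C(=C)C[Si](C)(C)C)[C@H](O1)C#C | intermediate
8 | trimethyl({2-[(4S,5R)-5-ethynyl-2,2-dimethyl-1,3-dioxolan-4-yl]oxiran-2-yl}methyl)silane, both epimers at the oxirane carbon | CC1(C)O[C@H](C2(C[Si](C)(C)C)CO2)[C@H](O1)C#C | intermediate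
9 | 2-[(4R,5R)-5-ethynyl-2,2-dimethyl-1,3-dioxolan-4-yl]prop-2-en-1-ol | CC1(C)O[C@H](C(=C)CO)[C@H](O1)C#C | intermediate
10 | tert-butyl({2-[(4R,5R)-5-ethynyl-2,2-dimethyl-1,3-dioxolan-4-yl]prop-2-en-1-yl}oxy)diphenylsilane | CC1(C)O[C@H](C(=C)CO[Si](c2ccccc2)(c2ccccc2)C(C)(C)C)[C@H](O1)C#C | intermediate
11 | (3R,4R)-2-({[tert-butyl(diphenyl)silyl]oxy}methyl)hex-1-en-5-yne-3,4-diol | O[C@H](C(=C)CO[Si](c1ccccc1)(c1ccccc1)C(C)(C)C)[C@H](O)C#C | intermediate
12 | (3R,4R)-2-({[tert-butyl(diphenyl)silyl]oxy}methyl)-4-[(4-methoxyphenyl)methoxy]hex-1-en-5-yn-3-ol | O[C@H](C(=C)CO[Si](c1ccccc1)(c1ccccc1)C(C)(C)C)[C@H](OCc1ccc(OC)cc1)C#C | intermediate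
13 | 3,6-dichloropyridazine | Clc1ccc(Cl)nn1 | starting material
14 | tributyl(1-ethoxyethenyl)stannane | CCCC[Sn](CCCC)(CCCC)C(=C)OCC | starting material
15 | 3-chloro-6-(1-ethoxyethenyl)pyridazine | CCOC(=C)c1ccc(Cl)nn1 | intermediate
16 | 3-{[(3R,4R)-2-({[tert-butyl(diphenyl)silyl]oxy}methyl)-4-[(4-methoxyphenyl)methoxy]hex-1-en-5-yn-3-yl]oxy}-6-(1-ethoxyethenyl)pyridazine | CCOC(=C)c1ccc(O[C@H](C(=C)CO[Si](c2ccccc2)(c2ccccc2)C(C)(C)C)[C@H](OCc2ccc(OC)cc2)C#C)nn1 | intermediate
17 | 1-(6-{[(3R,4R)-2-({[tert-butyl(diphenyl)silyl]oxy}methyl)-4-[(4-methoxyphenyl)methoxy]hex-1-en-5-yn-3-yl]oxy}pyridazin-3-yl)ethan-1-one | CC(=O)c1ccc(O[C@H](C(=C)CO[Si](c2ccccc2)(c2ccccc2)C(C)(C)C)[C@H](OCc2ccc(OC)cc2)C#C)nn1 | intermediate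
18 | 1-(6-{[(3R,4R)-2-({[tert-butyl(diphenyl)silyl]oxy}methyl)-4-hydroxyhex-1-en-5-yn-3-yl]oxy}pyridazin-3-yl)ethan-1-one | CC(=O)c1ccc(O[C@H](C(=C)CO[Si](c2ccccc2)(c2ccccc2)C(C)(C)C)[C@H](O)C#C)nn1 | intermediate
19 | 3-methylbutanoyl chloride | CC(C)CC(=O)Cl | starting material
20 | (3R,4R)-4-[(6-acetylpyridazin-3-yl)oxy]-5-({[tert-butyl(diphenyl)silyl]oxy}methyl)hex-5-en-1-yn-3-yl 3-methylbutanoate (key-step precursor) | CC(=O)c1ccc(O[C@H](C(=C)CO[Si](c2ccccc2)(c2ccccc2)C(C)(C)C)[C@H](OC(=O)CC(C)C)C#C)nn1 | intermediate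
21 | (3R,4R)-7-acetyl-3-(3-{[tert-butyl(diphenyl)silyl]oxy}prop-1-en-2-yl)-2-oxa-8,9-diazatricyclo[5.2.2.0(1,5)]undeca-5,8,10-trien-4-yl 3-methylbutanoate (bridgehead configuration not defined; lost on aromatisation) | CC(=O)C12N=NC3(O[C@H](C(=C)CO[Si](c4ccccc4)(c4ccccc4)C(C)(C)C)[C@H](OC(=O)CC(C)C)C3=C1)C=C2 | intermediate
22 | (2R,3R)-5-acetyl-2-(3-{[tert-butyl(diphenyl)silyl]oxy}prop-1-en-2-yl)-2,3-dihydro-1-benzofuran-3-yl 3-methylbutanoate (key-step product) | C=C(CO[Si](c1ccccc1)(c1ccccc1)C(C)(C)C)[C@H]1Oc2ccc(C(C)=O)cc2[C@H]1OC(=O)CC(C)C | intermediate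
23 | (2R,3R)-2-(3-{[tert-butyl(diphenyl)silyl]oxy}prop-1-en-2-yl)-5-[(1S)-1-hydroxyethyl]-2,3-dihydro-1-benzofuran-3-yl 3-methylbutanoate | C=C(CO[Si](c1ccccc1)(c1ccccc1)C(C)(C)C)[C@H]1Oc2ccc([C@H](C)O)cc2[C@H]1OC(=O)CC(C)C | intermediate
24 | 3-methylbut-2-enoic acid | CC(C)=CC(=O)O | starting material
25 | (1S)-1-[(2R,3R)-2-(3-{[tert-butyl(diphenyl)silyl]oxy}prop-1-en-2-yl)-3-[(3-methylbutanoyl)oxy]-2,3-dihydro-1-benzofuran-5-yl]ethyl 3-methylbut-2-enoate | C=C(CO[Si](c1ccccc1)(c1ccccc1)C(C)(C)C)[C@H]1Oc2ccc([C@H](C)OC(=O)C=C(C)C)cc2[C@H]1OC(=O)CC(C)C | intermediate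
26 | (1S)-1-[(2R,3R)-2-(3-hydroxyprop-1-en-2-yl)-3-[(3-methylbutanoyl)oxy]-2,3-dihydro-1-benzofuran-5-yl]ethyl 3-methylbut-2-enoate | C=C(CO)[C@H]1Oc2ccc([C@H](C)OC(=O)C=C(C)C)cc2[C@H]1OC(=O)CC(C)C | intermediate
27 | (1S)-1-[(2R,3R)-3-[(3-methylbutanoyl)oxy]-2-(3-oxoprop-1-en-2-yl)-2,3-dihydro-1-benzofuran-5-yl]ethyl 3-methylbut-2-enoate | C=C(C=O)[C@H]1Oc2ccc([C@H](C)OC(=O)C=C(C)C)cc2[C@H]1OC(=O)CC(C)C | target

Total step count: 15.
Longest linear sequence: 14 steps (1 to 27 through steps 1–6 and 8–15; step 7 is the side branch).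

Steps most likely to fail

Step 11. The cycloaddition may be outrun by other thermal channels: the O-to-N allyl shift of the heteroaryl ether, or ionisation and loss of the propargylic ester. The fallback sets out from 17 and comes back at 22. It runs the ring construction one stage earlier, on a substrate whose propargylic oxygen is an ether that cannot leave as an acid and that leaves the alkyne more electron-rich. Heating 17 under the same regime should pass through the bridged diaza adduct F1 to the 3-(4-methoxybenzyloxy)dihydrobenzofuran ketone F2. DDQ in wet CH2Cl2 would then free the 3-hydroxydihydrobenzofuran ketone F3, and acylation with 19 (pyridine, DMAP) returns to 22.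

Step 6. The two secondary hydroxyls may be discriminated poorly, with alkylation of the allylic oxygen or of both. The fallback sets out from 9 and comes back at 12, and fixes the regiochemistry by connectivity instead of by relative reactivity. Hydrolysis of the acetonide of 9 (AcOH/H2O) would give the triol (3R,4R)-2-methylidenehex-5-yne-1,3,4-triol F4. tBu2Si(OTf)2 with 2,6-lutidine silylates the primary hydroxyl first and can then close only onto the allylic oxygen, as a six-membered ring, to give the cyclic silylene F5 with the propargylic hydroxyl alone free. 4-Methoxybenzyl trichloroacetimidate with Sc(OTf)3 (cat.) converts it into the silylene 4-methoxybenzyl ether F6. HF·pyridine removes the silylene to give the diol 4-methoxybenzyl ether F7, whose primary allylic hydroxyl is silylated selectively with TBDPSCl and imidazole at low temperature to give 12.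

Step 8. Substitution at a chlorodiazine that is activated only weakly may be sluggish, and the alkoxide may degrade on prolonged warming. The fallback sets out from 12 and comes back at 17. The sodium alkoxide of 12 is added at −40 to 0 °C to 6-chloropyridazine-3-carbonitrile, a far more electrophilic partner, to give the pyridazinecarbonitrile ether F8. MeMgBr in excess (the first equivalent is spent on the alkyne hydrogen) adds to the nitrile to give, after quench, the N-unsubstituted ketimine F9, which dilute aqueous acid hydrolyses to 17.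

Further compounds
F1 | step 11 | 1-[(3R,4R)-3-(3-{[tert-butyl(diphenyl)silyl]oxy}prop-1-en-2-yl)-4-[(4-methoxyphenyl)methoxy]-2-oxa-8,9-diazatricyclo[5.2.2.0(1,5)]undeca-5,8,10-trien-7-yl]ethan-1-one (bridgehead configuration not defined) | CC(=O)C12N=NC3(O[C@H](C(=C)CO[Si](c4ccccc4)(c4ccccc4)C(C)(C)C)[C@H](OCc4ccc(OC)cc4)C3=C1)C=C2
F2 | step 11 | 1-[(2R,3R)-2-(3-{[tert-butyl(diphenyl)silyl]oxy}prop-1-en-2-yl)-3-[(4-methoxyphenyl)methoxy]-2,3-dihydro-1-benzofuran-5-yl]ethan-1-one | C=C(CO[Si](c1ccccc1)(c1ccccc1)C(C)(C)C)[C@H]1Oc2ccc(C(C)=O)cc2[C@H]1OCc1ccc(OC)cc1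
F3 | step 11 | 1-[(2R,3R)-2-(3-{[tert-butyl(diphenyl)silyl]oxy}prop-1-en-2-yl)-3-hydroxy-2,3-dihydro-1-benzofuran-5-yl]ethan-1-one | C=C(CO[Si](c1ccccc1)(c1ccccc1)C(C)(C)C)[C@H]1Oc2ccc(C(C)=O)cc2[C@H]1O
F4 | step 6 | (3R,4R)-2-methylidenehex-5-yne-1,3,4-triol | O[C@H](C(=C)CO)[C@H](O)C#C
F5 | step 6 | (1R)-1-[(4R)-2,2-di-tert-butyl-5-methylidene-1,3,2-dioxasilinan-4-yl]prop-2-yn-1-ol | CC(C)(C)[Si]1(C(C)(C)C)OCC(=C)[C@@H](O1)[C@H](O)C#C
F6 | step 6 | (4R)-2,2-di-tert-butyl-4-{(1R)-1-[(4-methoxyphenyl)methoxy]prop-2-yn-1-yl}-5-methylidene-1,3,2-dioxasilinane | CC(C)(C)[Si]1(C(C)(C)C)OCC(=C)[C@@H](O1)[C@H](OCc1ccc(OC)cc1)C#C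
F7 | step 6 | (3R,4R)-4-[(4-methoxyphenyl)methoxy]-2-methylidenehex-5-yne-1,3-diol | O[C@H](C(=C)CO)[C@H](OCc1ccc(OC)cc1)C#C
F8 | step 8 | 6-{[(3R,4R)-2-({[tert-butyl(diphenyl)silyl]oxy}methyl)-4-[(4-methoxyphenyl)methoxy]hex-1-en-5-yn-3-yl]oxy}pyridazine-3-carbonitrile | N#Cc1ccc(O[C@H](C(=C)CO[Si](c2ccccc2)(c2ccccc2)C(C)(C)C)[C@H](OCc2ccc(OC)cc2)C#C)nn1
F9 | step 8 | 1-(6-{[(3R,4R)-2-({[tert-butyl(diphenyl)silyl]oxy}methyl)-4-[(4-methoxyphenyl)methoxy]hex-1-en-5-yn-3-yl]oxy}pyridazin-3-yl)ethan-1-imine | CC(=N)c1ccc(O[C@H](C(=C)CO[Si](c2ccccc2)(c2ccccc2)C(C)(C)C)[C@H](OCc2ccc(OC)cc2)C#C)nn1
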